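(The rate constants stand for no real mixture, and the outcome is calculated.)

The amounts are what I want to know before spending any starting complex: how much of the charge stands as each complex when each flask is stopped.

    starting complex + incoming ligand → leaving ligand + complex with one exchanged (k1 = 11 /M/min)
    gas ⇌ incoming ligand, rate k2*(csat - [incoming ligand]) (k2 = 0.45 /min, csat = 1.2 mM)
    complex with one exchanged + incoming ligand → leaving ligand + complex with two exchanged (k3 = 9.5 /M/min)

all flasks: starting complex 32 mM; gas 1.2 mM (held)
- Sunday's: time 10 h
- Monday's: time 5.0 h

- at the start none of incoming ligand is dissolved
- run time (Sunday's): 10 h

1. which of these there is most of at the end, counted by the starting complex in it, Sunday's (starting complex / complex with two exchanged / complex with one exchanged)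
2. which of these there is most of at the end, counted by the starting complex in it, Monday's (starting complex / complex with two exchanged / complex with one exchanged)
3. final amount of the leader among these, as a percentage of the starting complex charged, in Sunday's
4. final amount of the leader among these, as a percentage of the starting complex charged, in Monday's

Each exchange takes one incoming ligand, so the charge demands 64.0 mM, and the saturated solution holds 1.2 mM, far less than that. What crosses from the gas is therefore, nearly enough, what reacts. The crossing rate is the transfer coefficient times the gap to saturation, so if the whole demand crosses within a run, the mean [incoming ligand] over that run is saturation minus the demand divided by transfer coefficient and run time: 0.726 mM for Monday's.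

I replace the curve by that mean. The complexes then fall pseudo-first-order, and one dimensionless number carries the run: the exposure, which is the rate constant of step 1 times mean [incoming ligand] times time. It splits into the exposure at saturation minus a toll of 1.56, the exposure a flask forgoes by keeping its dissolved ligand below saturation to feed the demand.

Sunday's exposure is 6.36 and Monday's 2.40. The rate constant of the second exchange is 0.864 of the first, so this reckoning leaves Sunday's with 0.174 % starting complex and 1.76 % complex with one exchanged, and Monday's with 9.11 % and 25.8 %.

Is one number enough? The toll assumes the whole demand is paid. Sunday's still owes 0.0165, much less than its exposure, so it stands. Monday's owes 0.344, and handing that back raises its exposure to 2.74, with 6.46 % and 21.5 %. I commit to complex with two exchanged at 98.1 % in Sunday's, and complex with two exchanged at 72.1 % in Monday's.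

The forecast names complex with two exchanged for both flasks, with 98 % (97 % to 99 %) in Sunday's and 70.5 % (67 % to 74 %) in Monday's, the latter lower than mine, on the ground that “the run is limited by gas transfer”.

The simulation gives complex with two exchanged at 98.1 % in Sunday's and complex with two exchanged at 70.5 % in Monday's. Monday's ends with 7.02 % of its starting complex, which reads as an exposure of 2.66, so the toll paid there is 1.30 of the 1.56. Sunday's read at 6.0 h, charged the whole toll of 1.56, reckons to an exposure of 3.19, which puts starting complex at 4.13 %, and that reading holds 3.56 %.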